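Readings and results were computed for an exercise, and the scatter is random.

A closed stirred flask starts its substrate at the full charge and lets it fall, while a well-mixed tank holds it at the outlet value. The question is what that difference does to the target.

| flask | substrate | remark | time |
|---|---|---|---|
| Tuesday's | 0.0010 M | run made earlier |  |
| Sunday's | 0.0014 M | run made earlier |  |
| Friday's | 0.0022 M | run made earlier |  |
| oak | 0.0010 M | a single well-mixed tank run continuously and read at steady state, 24.0 min in it on average |  |
| cedar | 0.0010 M | a single well-mixed tank run continuously and read at steady state, 8.0 min in it on average |  |
| alder | 0.0010 M | everything together in a closed stirred flask, run for 8.0 min | 8.0 min |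

- Tuesday's (time / min: target / %): 0.417: 7; 0.667: 11; 1.33: 30; 2.50: 49; 5.00: 51
- Sunday's (time / min: target / %): 0.500: 5; 1.50: 29; 3.00: 43; 5.00: 44; 6.00: 42
- Friday's (time / min: target / %): 0.500: 5; 1.00: 13; 2.00: 28; 3.00: 33; 6.00: 34

(scatter of a reading: 1.5 percentage points)

- the stated concentrations are those of everything mixed, before any reaction; amounts are the same in each set-up
- the earlier runs were made in a closed, stirred flask

- order of the set-ups by the amount of target at the outlet or at the end, in percent of the substrate put in, highest first (oak / cedar / alder)
- amount of target at the outlet or at the end, in percent of the substrate put in, oak
- amount of target at the outlet or at the end, in percent of the substrate put in, cedar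
- amount of target at the outlet or at the end, in percent of the substrate put in, alder

Time is the first setting. By hand, more time adds nothing once target stops rising, and Friday's run reads 33 % at 3.00 min and 34 % at 6.00 min, with a scatter of 1.5 percentage points.

The charge is the second. By hand, a waste path that grows with c_substrate takes more at a larger charge, and the last reading does fall from 51 % in Tuesday's run to 34 % in Friday's. Dividing the waste rate by the rate towards target removes time. That ratio is taken as a coefficient times c_substrate, so the share of reacted substrate reaching target is 1/(1 + coefficient × c_substrate). Between these runs, each extra unit of charge yielded 19.8 % as target, read as the share at the middle concentration. The waste coefficient, a selectivity factor per unit of c_substrate, therefore reads 2530 M⁻¹.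

The vessel is the third. Alder passes through every concentration from the charge downwards, and averaging the share gives 49.9 %. A tank works at one concentration. Taking 1.33 min from Tuesday's climb as a rough reaction time for the substrate, this reckoning puts c_substrate in oak at about 5.25 × 10⁻⁵ M and target there at about 83.7 %. For cedar, with 8.00 min in the tank on average, it puts c_substrate at about 1.43 × 10⁻⁴ M and target at about 63.0 %.

The forecast gives the same order, oak > cedar > alder, with 85 %, 72 % and 51 %, on the ground that “In a well-mixed tank the reactive species stays dilute, so selectivity improves.” Its tanks stand higher than this reckoning, cedar by 9 points.

The set-ups give oak > cedar > alder: oak 87.6 %, cedar 70.3 %, alder 52.0 %.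

    substrate → intermediate A (k = 0.0239 s⁻¹)
    intermediate A → intermediate B (k = 0.0386 s⁻¹)
    intermediate B → target (k = 0.0489 s⁻¹)
    2 substrate → self-condensation product (k = 8.42 M⁻¹ s⁻¹)
    substrate + intermediate A → side product (k = 41.3 M⁻¹ s⁻¹)

Oak's substrate stood at 2.70 × 10⁻⁵ M, where the waste coefficient gives a share of 93.6 %. Applied to the part of oak's charge that is no longer substrate, intermediate A or intermediate B, this gives 88.4 %, against 87.6 %. Cedar, at 7.23 × 10⁻⁵ M, gives 72.6 % in the same way, against 70.3 %. Alder holds 52.0 % of target at 8.0 min, and after 80.0 min, ten times as long, it holds 52.0 %.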